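(Readings and results are calculated with made-up constants; the scatter is artificial.)

Cross product is slow to come, 16.5 % of the solid in the ash run after 60.0 h, so we ask what is already over by the time it forms, going up a ladder of times.

| setting | larch | ash | elm | beta | gamma | theta | zeta | alpha |
|---|---|---|---|---|---|---|---|---|
| solid substrate | 18 mM | 9 mM | 36 mM | 18 mM | 18 mM | 18 mM | 18 mM | 18 mM |
| partner | 19.8 mM | 19.8 mM | 19.8 mM | 19.8 mM (in portions, 3, over 10 h) | 19.8 mM (fed, over 10 h) | 19.8 mM | 19.8 mM | 19.8 mM |
| second substrate | 9 mM | 9 mM | 9 mM | 9.00 mM | 9.00 mM | 9.00 mM | 9.00 mM | 9.00 mM (fed, over 10 h) |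
| temperature | 95 °C | 110 °C | 95 °C | 110 °C |  |  | 110 °C | 110 °C |
| remark | run made earlier | run made earlier | run made earlier | first portion at the start, last at 10 h | the addition at 90 °C, then warmed to 110 °C; the feed brings no volume worth counting | everything together at the start at 90 °C, warmed to 110 °C at 10 h | everything together at the start | all else is in the flask from the start; the feed brings no volume worth counting |
| time |  |  |  | 50 h | 50 h | 50 h | 50 h | 50 h |

- larch (time / h: cross product / %, target / %): 10.0: 3.7, 2.6; 20.0: 2.5, 3.5; 30.0: 4.0, 3.6; 40.0: 3.9, 4.3; 48.0: 4.1, 4.5; 60.0: 3.3, 5.7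
- ash (time / h: cross product / %, target / %): 4.00: 4.7, 5.3; 12.0: 9.6, 7.5; 20.0: 11.1, 8.5; 30.0: 12.4, 6.3; 50.0: 15.3, 8.0; 60.0: 16.5, 7.6
- elm (time / h: cross product / %, target / %): 8.00: 0.6, 0.7; 25.0: 2.0, 1.8; 40.0: 2.1, 3.1; 60.0: 2.1, 2.6; 96.0: 2.9, 3.0; 120: 2.2, 2.7

(each reading ± 0.5 percentage points)

- as a solid, counted per litre of solution: solid substrate
- what was read earlier has a scatter of 0.5 percentage points, one standard deviation
- at the start none of the solid substrate is in solution

- the flask that comes out highest in amount of cross product, in percent of the solid substrate charged, or "all alike" when all lie within 1.5 percentage points (beta / gamma / theta / zeta / alpha / all alike)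
- cross product at the end, in percent of the solid substrate charged, beta
- cross product at the end, in percent of the solid substrate charged, gamma
- cross product at the end, in percent of the solid substrate charged, theta
- cross product at the end, in percent of the solid substrate charged, zeta
- cross product at the end, in percent of the solid substrate charged, alpha

The first rung is the dissolving. At 40.0 h and 95 °C, larch with 18 mM of solid holds 0.702 mM of cross product, and elm with 36 mM holds 0.756 mM. We therefore take the dissolved amount as steady while solid remains. Each step using it then runs pseudo-first-order: target grows with the partner present, cross product with the second substrate present.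

The next rung is the partner. In ash, target levels off from 20.0 h on at a mean of 7.60 %, and it has 5.3 % at 4.00 h. Taking the loss as first order, we read from this a half-life of the partner in ash at 110 °C, the time in which the partner still able to make target halves:

half-life = 4.00 h × ln 2 / ln(plateau / (plateau − target at 4.00 h)) = 2.32 h

The last rung is the second substrate. Cross product in ash forms on average at 0.106 mM h⁻¹ up to 4.00 h and at 0.0123 mM h⁻¹ from 30.0 h to 60.0 h. We take the ratio of these two readings, 11.6 %, as a rough share of second substrate that outlives the partner in ash.

In alpha, the middle of the feed comes at 5.00 h, when our half-life leaves this share of the partner: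

22.4 %

We let a portion arriving then stand for the whole feed; it faces that fraction of the exposure to partner, so we raise the surviving share to that power:

surviving share = 61.7 %

cross product in alpha ≈ surviving share × early rate × time after the feed = 14.5 %

For zeta, the ash reading at 50.0 h, taken as the same amount in mM, gives 7.65 %, so we put alpha above zeta. We reckon no number for the other flasks.

The forecast gives beta 8.8 %, gamma 6.5 %, theta 5.8 %, zeta 7.7 % and alpha 6.3 %, and it names beta highest; of alpha it says “Feeding second substrate loses the early burst”. On alpha it parts from our 14.5 %.

The flasks give beta 11.3 %, gamma 7.24 %, theta 5.39 %, zeta 7.89 % and alpha 17.2 %, so alpha comes out highest.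

    starting material + second substrate → cross product (k = 22.0 M⁻¹ h⁻¹, Ea = 71.0 kJ mol⁻¹)
    starting material + partner → target (k = 14.0 M⁻¹ h⁻¹, Ea = 71.0 kJ mol⁻¹)
    partner ⇌ dormant form (K = 0.650, k = 1.90 h⁻¹, Ea = 117 kJ mol⁻¹, ΔH = −47.0 kJ mol⁻¹)
    solid substrate ⇌ starting material, rate k4*(cs4 - [starting material]) while solid is left; crystals form when [starting material] > cs4 (solubility = 1.10 mM, k = 10.0 h⁻¹)
    partner → decomposed reagent (k = 0.250 h⁻¹, Ea = 111 kJ mol⁻¹)
    second substrate + partner → second product (k = 39.0 M⁻¹ h⁻¹, Ea = 56.0 kJ mol⁻¹)
    (constants at 110 °C)

In alpha, the step from partner to decomposed reagent has 68 % of its turnover behind it at 5.00 h, while the dissolving of solid substrate reaches 75 % of its own at 25.0 h. Half of alpha's second product is formed by 5.91 h, which is 2.55 of our half-lives, and alpha ends with 4.41 mM of it against 7.16 mM in zeta. For the neighbouring flask, alpha with 50 mM of partner, the same half-life, with the exposure scaled to the partner charge, reckons 6.94 %, and that flask gives 6.86 %.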